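**Count first.** Before committing to beta for complex with one exchanged, count how many half-lives of its fading lie ahead of the reading at 5.0 min.

| setting | amber | violet | epsilon | beta |
|---|---|---|---|---|
| starting complex | 1 mM | 1 mM | 1.0 mM | 1.0 mM |
| incoming ligand | 0.52 mM | 1.9 mM | 3.00 mM | 0.800 mM |
| remark | run made earlier | run made earlier |  |  |
| time |  |  | 5.0 min | 5.0 min |

| run | time / min | complex with one exchanged / % | complex with two exchanged / % |
|---|---|---|---|
| amber | 0.417 | 11.4 | 4.0 |
| amber | 0.833 | 10.5 | 10.2 |
| amber | 1.33 | 8.9 | 11.0 |
| amber | 2.50 | 2.9 | 11.3 |
| amber | 5.00 | 0.3 | 12.2 |
| violet | 0.417 | 15.9 | 32.7 |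
| violet | 0.833 | 9.7 | 51.2 |
| violet | 1.33 | 6.7 | 58.9 |
| violet | 2.50 | 1.3 | 64.3 |
| violet | 5.00 | 1.4 | 71.4 |

(scatter of a reading: 1 percentage point)



- which of these holds the largest part of the starting complex at the end of epsilon (starting complex / complex with two exchanged / complex with one exchanged)
- which of these holds the largest part of the starting complex at the end of beta (starting complex / complex with two exchanged / complex with one exchanged)
- final complex with one exchanged in beta, as a percentage of the starting complex charged

**Fast rung.** Start with what happens while the exchange runs. In violet at 0.417 min, complex with two exchanged already reads 32.7 %, twice the 15.9 % of complex with one exchanged, so the second exchange follows closely on the first.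

**Middle rung.** Next find the stall. In amber, complex with two exchanged reads 11.0 % at 1.33 min and 11.3 % at 2.50 min, a rise of just 0.3 percentage points.

**Slow rung.** Over those same minutes, amber's complex with one exchanged falls from 8.9 % to 2.9 %, a loss of 6 points against that rise. Treat this as a first-order loss and read the fade half-life, the time in which complex with one exchanged halves after the stall: 0.723 min. It is a reading and carries the scatter of both points.

**Last rung.** From 2.50 min to 5.0 min lie 3.46 fade half-lives. No earlier run was made at beta's charge of 0.800 mM, so borrow amber's 2.9 % at 2.50 min as my rough start for beta, a guess at beta's amount and no bound on it. Fading it gives 0.264 %.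

**The forecast.** It names complex with two exchanged for epsilon and starting complex for beta, and gives 0.5 % for beta, saying “it is near zero by 5 min”. My figure is lower than its figure; a single reading scatters by 1 point.

    starting complex + incoming ligand → leaving ligand + complex with one exchanged (k = 23.5 M⁻¹ s⁻¹)
    complex with one exchanged + incoming ligand → leaving ligand + complex with two exchanged (k = 68.0 M⁻¹ s⁻¹)
    complex with one exchanged → side product (k = 0.0187 s⁻¹)

**The result.** Epsilon ends with most in complex with two exchanged, at 86.9 %. Beta ends with most in starting complex, at 44.1 %, and holds 0.815 % of complex with one exchanged. In beta at 5.00 min, that complex is still made at 0.434 of the rate it is used up. Fading beta's 4.26 % from 2.50 min with 0.723 min gives 0.388 %. The same count takes epsilon's 0.252 % at 2.50 min to 0.0229 %, and epsilon shows 0 %.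

The numbers in the tables come from a simulation for an exercise; noise was put on by code.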